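**Retrosynthetic overview**

1. The target is a (3R)-isoflavan whose ring B carries a fused 2,2-dimethylpyran (ring D). It is unveiled last: fluoride frees the phenols and the 4'-phenoxide expels a sulfinate from C4 of ring D, creating C3=C4. The C6 prenyl group comes from a Stille coupling at an aryl bromide carried from the start.
2. Ring D is cut at two C–C bonds, CMe2–CH2 and CH–C3' (ring B). A photoredox decarboxylative radical (4+2) annulation joins the N-acyloxyphthalimide of a 2-aryloxyisobutyric acid with phenyl vinyl sulfone and closes on the arene.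
3. Enabling feature: the ring-D oxygen on C2' of ring B is bonded to a quaternary CMe2 carbon (a latent tertiary α-aryloxy radical, i.e. an aryloxyisobutyric acid). C3' is the only unsubstituted carbon ortho to that oxygen and lies between O2' and O4'. The 4'-OH ortho to the new benzylic carbon later drives the elimination.
4. The (3R)-isoflavan core comes from an isoflavone by Ru-catalysed asymmetric transfer hydrogenation with dynamic kinetic resolution, then ionic deoxygenation. The isoflavone comes from a Suzuki coupling of a 3-iodochromone (rings A and C) with a ring-B boronate that already bears the isobutyrate on O2'.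
5. Ring order: ring C (chromone) first; rings A and B are bought as arenes; ring D last.

Key step: step 10

Assumption: the sulfonyl-bearing carbon created in the key step forms as a mixture of epimers; it becomes sp2 in the last step, so the mixture is carried on and its SMILES carry no descriptor at that carbon.

**Route**

Step 1
Reactants: 1 bromoresacetophenone (1-(5-bromo-2,4-dihydroxyphenyl)ethan-1-one)
Product: 2 mono-silyl ether (1-[5-bromo-2-hydroxy-4-(triisopropylsilyloxy)phenyl]ethan-1-one)
Conditions: TIPSCl (1.1 equiv), imidazole, DMF, 0 °C to rt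
Reagents that add atoms: chlorotriisopropylsilane, CC(C)[Si](Cl)(C(C)C)C(C)C
Why: Silyl ether formation; the 2-hydroxyl is tied up in a hydrogen bond to the acetyl carbonyl, so the bulky silyl chloride should take only the 4-hydroxyl.

Step 2
Reactants: 2 mono-silyl ether
Product: 4 iodochromone (6-bromo-3-iodo-7-(triisopropylsilyloxy)-4H-chromen-4-one), via enaminone 3 (not isolated)
Conditions: Me2NCH(OMe)2, toluene, 90 °C; evaporation; then I2, CHCl3, rt
Reagents that add atoms: N,N-dimethylformamide dimethyl acetal, COC(OC)N(C)C; iodine, II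
Why: Enaminone condensation at the acetyl methyl followed by iodine-induced cyclisation with loss of dimethylamine (the standard 3-iodochromone synthesis) should close ring C and place the coupling handle on C3.

Step 3
Reactants: 5 bromoresorcinol (4-bromobenzene-1,3-diol)
Product: 6 mono-silyl bromophenol (2-bromo-5-(triisopropylsilyloxy)phenol)
Conditions: TIPSCl (1.0 equiv), imidazole, CH2Cl2, −20 to 0 °C
Reagents that add atoms: chlorotriisopropylsilane, CC(C)[Si](Cl)(C(C)C)C(C)C
Why: Silyl ether formation under steric control: the hydroxyl para to bromine has two hydrogen neighbours whereas the other is flanked by bromine, so one equivalent of the bulky chloride at low temperature should silylate the former.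

Step 4
Reactants: 6 mono-silyl bromophenol; 7 tert-butyl 2-bromo-2-methylpropanoate
Product: 8 aryl ether ester (tert-butyl 2-[2-bromo-5-(triisopropylsilyloxy)phenoxy]-2-methylpropanoate)
Conditions: K2CO3, MeCN, 70 °C
Reagents that add atoms: none
Why: Williamson-type O-alkylation of the phenoxide with the α-bromoisobutyrate (the etherification used to make fibrates) should install the quaternary O–CMe2 carbon, which guards O2' of ring B until it becomes the radical centre.

Step 5
Reactants: 8 aryl ether ester
Product: 9 arylboronate (tert-butyl 2-methyl-2-[2-(4,4,5,5-tetramethyl-1,3,2-dioxaborolan-2-yl)-5-(triisopropylsilyloxy)phenoxy]propanoate)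
Conditions: B2pin2, Pd(dppf)Cl2 (3 mol%), KOAc, 1,4-dioxane, 90 °C
Reagents that add atoms: bis(pinacolato)diboron, CC1(C)OB(OC1(C)C)B1OC(C)(C)C(C)(C)O1
Why: Miyaura borylation of the aryl bromide; the ester has no α-hydrogen and the silyl ether is inert to KOAc, so only the C–Br bond should react.

Step 6
Reactants: 4 iodochromone; 9 arylboronate
Product: 10 isoflavone (tert-butyl 2-{2-[6-bromo-4-oxo-7-(triisopropylsilyloxy)-4H-chromen-3-yl]-5-(triisopropylsilyloxy)phenoxy}-2-methylpropanoate)
Conditions: Pd(dppf)Cl2 (5 mol%), K3PO4, 1,4-dioxane/H2O (10:1), 60 °C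
Reagents that add atoms: none
Why: Suzuki–Miyaura coupling; zerovalent palladium should insert into the weak C3–I bond of the iodochromone much faster than into the electron-rich aryl bromide flanked by the silyloxy group, so the bromine on ring A is kept.

Step 7
Reactants: 10 isoflavone
Product: 12 cis-isoflavan-4-ol (tert-butyl 2-{2-[(3R,4R)-6-bromo-4-hydroxy-7-(triisopropylsilyloxy)chroman-3-yl]-5-(triisopropylsilyloxy)phenoxy}-2-methylpropanoate), via isoflavanone 11 (not isolated)
Conditions: RuCl[(R,R)-TsDPEN](p-cymene) (5 mol%), HCO2H/Et3N (5:2), EtOAc, 40 °C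
Reagents that add atoms: none
Why: Noyori–Ikariya asymmetric transfer hydrogenation with dynamic kinetic resolution: conjugate reduction should give the isoflavanone, whose C3 epimerises rapidly under Et3N, and the (R,R) catalyst should reduce the (3R) ketone faster with hydride delivered anti to the 3-aryl group, which sets C3 as R and C4 as R (cis).

Step 8
Reactants: 12 cis-isoflavan-4-ol
Product: 14 isoflavan acid (2-{2-[(3R)-6-bromo-7-(triisopropylsilyloxy)chroman-3-yl]-5-(triisopropylsilyloxy)phenoxy}-2-methylpropanoic acid), via tert-butyl ester 13 (not isolated)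
Conditions: Et3SiH (5 equiv), CF3CO2H/CH2Cl2 (1:4), −20 °C to rt
Reagents that add atoms: none
Why: Ionic hydrogenation: the C4 benzylic cation, stabilised by the para silyloxy group and the ortho ring oxygen of ring A, should be trapped by the silane before C3 is disturbed, and the same acid then cleaves the tert-butyl ester by acidolysis while the aryl silyl ethers and the aryl bromide survive.

Step 9
Reactants: 14 isoflavan acid
Product: 15 N-acyloxyphthalimide (1,3-dioxoisoindolin-2-yl ester of 14)
Conditions: N-hydroxyphthalimide, N,N'-diisopropylcarbodiimide, DMAP (10 mol%), CH2Cl2, rt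
Reagents that add atoms: N-hydroxyphthalimide, O=C1c2ccccc2C(=O)N1O
Why: Carbodiimide (Steglich-type) esterification should give the redox-active ester of the hindered tertiary acid without touching the silyl ethers or the bromide.

Step 10
Reactants: 15 N-acyloxyphthalimide; 16 phenyl vinyl sulfone
Product: 17 bromo sulfonyl-dihydropyran ((3R)-6-bromo-3-[2,2-dimethyl-4-(phenylsulfonyl)-5-(triisopropylsilyloxy)chroman-8-yl]-7-(triisopropylsilyloxy)chroman, both epimers at the sulfonyl carbon)
Conditions: fac-Ir(ppy)3 (1 mol%), 16 (3 equiv), degassed DMSO, blue LEDs (450 nm), rt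
Reagents that add atoms: none
Why: Photoexcited fac-Ir(ppy)3 should reduce the N-acyloxyphthalimide, which loses phthalimide anion and CO2 to give the tertiary 2-aryloxy-2-propyl radical; this nucleophilic radical adds to the CH2 terminus of the vinyl sulfone (new CMe2–CH2 bond), the electrophilic α-sulfonyl radical attacks C3' of ring B (new CH–aryl bond), and the cyclohexadienyl radical is oxidised by the tetravalent iridium complex and deprotonated by phthalimide anion, so the cycle is redox-neutral. The closest known reaction type is the photoredox (4+2) radical annulation of N-hydroxyphthalimide esters of 2-aryloxy carboxylic acids with electron-poor olefins to chromans (decarboxylative Giese addition followed by homolytic aromatic substitution). Ring D closes in a 6-membered mode by ortho attack (6-endo with respect to the C2'–C3' aromatic bond), whereas 5-membered ipso attack at C2' is reversible and unproductive. The one new stereocentre, the sulfonyl-bearing carbon, is not controlled and need not be, because it becomes sp2 in step 12; C3 of the isoflavan is remote and untouched. The step needs site selectivity on ring B and addition before cyclisation: the tether on O2' can only reach C3' because C1' carries the chroman, C3' lies between two oxygen substituents and so matches the electrophilic radical, and the polarity match (nucleophilic α-oxy radical with the sulfone, electrophilic α-sulfonyl radical with the arene) orders the two bond formations, while the aryl bromide and silyl ethers are inert to the catalyst.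

Step 11
Reactants: 17 bromo sulfonyl-dihydropyran; 18 tributyl(3-methylbut-2-en-1-yl)stannane
Product: 19 prenylated sulfone ((3R)-3-[2,2-dimethyl-4-(phenylsulfonyl)-5-(triisopropylsilyloxy)chroman-8-yl]-6-(3-methylbut-2-en-1-yl)-7-(triisopropylsilyloxy)chroman)
Conditions: Pd(PPh3)4 (10 mol%), DMF, 100 °C
Reagents that add atoms: none
Why: Migita–Kosugi–Stille coupling; after transmetalation the allyl group should be transferred through its unsubstituted terminus to give the linear prenyl arene at C6, the position fixed by the bromine of the starting acetophenone, under neutral conditions that leave the sulfone and silyl ethers intact.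

Step 12
Reactants: 19 prenylated sulfone
Product: 22 target ((3R)-3-(5-hydroxy-2,2-dimethyl-2H-chromen-8-yl)-6-(3-methylbut-2-en-1-yl)chroman-7-ol), via diphenol sulfone 20 (not isolated), via quinone methide 21 (not isolated)
Conditions: Bu4NF (3 equiv), THF (0.02 M), 0 °C to rt; then DBU (3 equiv), 50 °C; aq NH4Cl
Reagents that add atoms: none
Why: Fluoride desilylation frees both phenols, the 4'-phenoxide ortho to the sulfonyl-bearing benzylic carbon should expel benzenesulfinate (base-induced o-quinone methide formation as known for 2-(1-sulfonylalkyl)phenols), and DBU-mediated deprotonation of the ring-D CH2 should tautomerise the quinone methide to the aromatic 2H-chromene, the concerted 1,5-hydrogen shift being geometrically impossible here; C3 of the isoflavan is remote and unaffected.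

**Compound list**

1 | 1-(5-bromo-2,4-dihydroxyphenyl)ethan-1-one | CC(=O)c1cc(Br)c(O)cc1O | starting material
2 | 1-[5-bromo-2-hydroxy-4-(triisopropylsilyloxy)phenyl]ethan-1-one | CC(=O)c1cc(Br)c(O[Si](C(C)C)(C(C)C)C(C)C)cc1O | intermediate
3 | (E)-1-[5-bromo-2-hydroxy-4-(triisopropylsilyloxy)phenyl]-3-(dimethylamino)prop-2-en-1-one | CN(C)/C=C/C(=O)c1cc(Br)c(O[Si](C(C)C)(C(C)C)C(C)C)cc1O | intermediate
4 | 6-bromo-3-iodo-7-(triisopropylsilyloxy)-4H-chromen-4-one | O=c1c(I)coc2cc(O[Si](C(C)C)(C(C)C)C(C)C)c(Br)cc12 | intermediate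
5 | 4-bromobenzene-1,3-diol | Oc1ccc(Br)c(O)c1 | starting material
6 | 2-bromo-5-(triisopropylsilyloxy)phenol | CC(C)[Si](Oc1ccc(Br)c(O)c1)(C(C)C)C(C)C | intermediate
7 | tert-butyl 2-bromo-2-methylpropanoate | CC(C)(Br)C(=O)OC(C)(C)C | starting material
8 | tert-butyl 2-[2-bromo-5-(triisopropylsilyloxy)phenoxy]-2-methylpropanoate | CC(C)[Si](Oc1ccc(Br)c(OC(C)(C)C(=O)OC(C)(C)C)c1)(C(C)C)C(C)C | intermediate
9 | tert-butyl 2-methyl-2-[2-(4,4,5,5-tetramethyl-1,3,2-dioxaborolan-2-yl)-5-(triisopropylsilyloxy)phenoxy]propanoate | CC(C)[Si](Oc1ccc(B2OC(C)(C)C(C)(C)O2)c(OC(C)(C)C(=O)OC(C)(C)C)c1)(C(C)C)C(C)C | intermediate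
10 | tert-butyl 2-{2-[6-bromo-4-oxo-7-(triisopropylsilyloxy)-4H-chromen-3-yl]-5-(triisopropylsilyloxy)phenoxy}-2-methylpropanoate | CC(C)[Si](Oc1ccc(-c2coc3cc(O[Si](C(C)C)(C(C)C)C(C)C)c(Br)cc3c2=O)c(OC(C)(C)C(=O)OC(C)(C)C)c1)(C(C)C)C(C)C | intermediate
11 | tert-butyl 2-{2-[6-bromo-4-oxo-7-(triisopropylsilyloxy)chroman-3-yl]-5-(triisopropylsilyloxy)phenoxy}-2-methylpropanoate (C3 epimerising) | CC(C)[Si](Oc1ccc(C2COc3cc(O[Si](C(C)C)(C(C)C)C(C)C)c(Br)cc3C2=O)c(OC(C)(C)C(=O)OC(C)(C)C)c1)(C(C)C)C(C)C | intermediate
12 | tert-butyl 2-{2-[(3R,4R)-6-bromo-4-hydroxy-7-(triisopropylsilyloxy)chroman-3-yl]-5-(triisopropylsilyloxy)phenoxy}-2-methylpropanoate (3,4-cis) | Brc1cc2c(cc1O[Si](C(C)C)(C(C)C)C(C)C)OC[C@@H](c1ccc(O[Si](C(C)C)(C(C)C)C(C)C)cc1OC(C)(C)C(=O)OC(C)(C)C)[C@H]2O | intermediate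
13 | tert-butyl 2-{2-[(3R)-6-bromo-7-(triisopropylsilyloxy)chroman-3-yl]-5-(triisopropylsilyloxy)phenoxy}-2-methylpropanoate | Brc1cc2c(cc1O[Si](C(C)C)(C(C)C)C(C)C)OC[C@@H](c1ccc(O[Si](C(C)C)(C(C)C)C(C)C)cc1OC(C)(C)C(=O)OC(C)(C)C)C2 | intermediate
14 | 2-{2-[(3R)-6-bromo-7-(triisopropylsilyloxy)chroman-3-yl]-5-(triisopropylsilyloxy)phenoxy}-2-methylpropanoic acid | Brc1cc2c(cc1O[Si](C(C)C)(C(C)C)C(C)C)OC[C@@H](c1ccc(O[Si](C(C)C)(C(C)C)C(C)C)cc1OC(C)(C)C(=O)O)C2 | intermediate
15 | 1,3-dioxoisoindolin-2-yl 2-{2-[(3R)-6-bromo-7-(triisopropylsilyloxy)chroman-3-yl]-5-(triisopropylsilyloxy)phenoxy}-2-methylpropanoate | Brc1cc2c(cc1O[Si](C(C)C)(C(C)C)C(C)C)OC[C@@H](c1ccc(O[Si](C(C)C)(C(C)C)C(C)C)cc1OC(C)(C)C(=O)ON1C(=O)c3ccccc3C1=O)C2 | intermediate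
16 | phenyl vinyl sulfone | C=CS(=O)(=O)c1ccccc1 | starting material
17 | (3R)-6-bromo-3-[2,2-dimethyl-4-(phenylsulfonyl)-5-(triisopropylsilyloxy)chroman-8-yl]-7-(triisopropylsilyloxy)chroman (both epimers at the sulfonyl carbon) | Brc1cc2c(cc1O[Si](C(C)C)(C(C)C)C(C)C)OC[C@@H](c1ccc(O[Si](C(C)C)(C(C)C)C(C)C)c3c1OC(C)(C)CC3S(=O)(=O)c1ccccc1)C2 | intermediate
18 | tributyl(3-methylbut-2-en-1-yl)stannane | CCCC[Sn](CCCC)(CCCC)CC=C(C)C | starting material
19 | (3R)-3-[2,2-dimethyl-4-(phenylsulfonyl)-5-(triisopropylsilyloxy)chroman-8-yl]-6-(3-methylbut-2-en-1-yl)-7-(triisopropylsilyloxy)chroman | CC(C)=CCc1cc2c(cc1O[Si](C(C)C)(C(C)C)C(C)C)OC[C@@H](c1ccc(O[Si](C(C)C)(C(C)C)C(C)C)c3c1OC(C)(C)CC3S(=O)(=O)c1ccccc1)C2 | intermediate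
20 | (3R)-3-[5-hydroxy-2,2-dimethyl-4-(phenylsulfonyl)chroman-8-yl]-6-(3-methylbut-2-en-1-yl)chroman-7-ol | CC(C)=CCc1cc2c(cc1O)OC[C@@H](c1ccc(O)c3c1OC(C)(C)CC3S(=O)(=O)c1ccccc1)C2 | intermediate
21 | o-quinone methide of ring B: 8-[(3R)-7-hydroxy-6-(3-methylbut-2-en-1-yl)chroman-3-yl]-2,2-dimethyl-2,3-dihydrochromen-5-one with the exocyclic C4=C4a double bond | CC(C)=CCc1cc2c(cc1O)OC[C@@H](C1=C3OC(C)(C)CC=C3C(=O)C=C1)C2 | intermediate
22 | (3R)-3-(5-hydroxy-2,2-dimethyl-2H-chromen-8-yl)-6-(3-methylbut-2-en-1-yl)chroman-7-ol | CC(C)=CCc1cc2c(cc1O)OC[C@@H](c1ccc(O)c3c1OC(C)(C)C=C3)C2 | target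

**Step count and risks**

Total step count: 12. Longest linear sequence: 10 steps (steps 3 to 12, from 4-bromobenzene-1,3-diol).

Steps most likely to fail:

Step 10. After the Giese addition, the α-sulfonyl radical may be reduced, add to a second molecule of sulfone or attack ipso instead of closing at C3', which is crowded by the neighbouring silyloxy group; open-chain sulfone or telomers would result. The fallback closes ring D by a pericyclic sequence through the aryl–CH and O–CMe2 bonds. It sets out from 15. Iron-catalysed decarboxylative ethynylation of the redox-active ester (HC≡CMgBr, FeBr2 cat., THF/NMP, −15 °C) should give the aryl 1,1-dimethylpropargyl ether F1. Heating in N,N-diethylaniline at 150 °C (aromatic propargyl Claisen rearrangement, 1,5-hydrogen shift, oxa-6π electrocyclisation; again C3' is the only free ortho carbon) should give the bromochromene F2. Stille coupling with 18 under the conditions of step 11 should give the bis-silyl ether of the target F3, and Bu4NF in THF should then give 22, where the fallback rejoins the route.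

Step 12. The quinone methide may be captured by water from the fluoride source, by sulfinate or by a phenoxide of a second molecule (dimers, oligomers) faster than it tautomerises. The fallback avoids the quinone methide and uses the classical chromanone, chromanol, chromene sequence. It sets out from 19. Deprotonation α to the sulfone (LDA, THF, −78 °C) and oxidation with MoO5(pyridine)(HMPA) (oxidative desulfonylation) should give the chromanone F4. NaBH4 in MeOH/THF at 0 °C should give the chromanol F5. Bu4NF in THF, then pyridinium p-toluenesulfonate in toluene at 60 °C, should remove the silyl groups to the triol F6 and dehydrate its doubly oxygen-activated benzylic alcohol, giving 22, where the fallback rejoins the route.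

Step 8. The C4 cation may lose the C3 proton or take a 1,2-hydride shift from C3 before the silane traps it, which would erode the configuration at C3. The fallback is a radical (Barton–McCombie) deoxygenation that never makes a cation at C4. It sets out from 12. NaH, CS2 and MeI in THF at 0 °C should give the xanthate F7. Bu3SnH (1.2 equiv) and AIBN in toluene at 80 °C should give 13, here isolated, where the fallback rejoins the route; CF3CO2H/CH2Cl2 then converts 13 into 14 as in step 8.

Further compounds
F1 | step 10 | (3R)-6-bromo-3-[2-(2-methylbut-3-yn-2-yloxy)-4-(triisopropylsilyloxy)phenyl]-7-(triisopropylsilyloxy)chroman | Brc1cc2c(cc1O[Si](C(C)C)(C(C)C)C(C)C)OC[C@@H](c1ccc(O[Si](C(C)C)(C(C)C)C(C)C)cc1OC(C)(C)C#C)C2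
F2 | step 10 | (3R)-6-bromo-3-[2,2-dimethyl-5-(triisopropylsilyloxy)-2H-chromen-8-yl]-7-(triisopropylsilyloxy)chroman | Brc1cc2c(cc1O[Si](C(C)C)(C(C)C)C(C)C)OC[C@@H](c1ccc(O[Si](C(C)C)(C(C)C)C(C)C)c3c1OC(C)(C)C=C3)C2
F3 | step 10 | (3R)-3-[2,2-dimethyl-5-(triisopropylsilyloxy)-2H-chromen-8-yl]-6-(3-methylbut-2-en-1-yl)-7-(triisopropylsilyloxy)chroman | CC(C)=CCc1cc2c(cc1O[Si](C(C)C)(C(C)C)C(C)C)OC[C@@H](c1ccc(O[Si](C(C)C)(C(C)C)C(C)C)c3c1OC(C)(C)C=C3)C2
F4 | step 12 | 2,2-dimethyl-8-[(3R)-6-(3-methylbut-2-en-1-yl)-7-(triisopropylsilyloxy)chroman-3-yl]-5-(triisopropylsilyloxy)chroman-4-one | CC(C)=CCc1cc2c(cc1O[Si](C(C)C)(C(C)C)C(C)C)OC[C@@H](c1ccc(O[Si](C(C)C)(C(C)C)C(C)C)c3c1OC(C)(C)CC3=O)C2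
F5 | step 12 | 2,2-dimethyl-8-[(3R)-6-(3-methylbut-2-en-1-yl)-7-(triisopropylsilyloxy)chroman-3-yl]-5-(triisopropylsilyloxy)chroman-4-ol (both epimers at C4) | CC(C)=CCc1cc2c(cc1O[Si](C(C)C)(C(C)C)C(C)C)OC[C@@H](c1ccc(O[Si](C(C)C)(C(C)C)C(C)C)c3c1OC(C)(C)CC3O)C2
F6 | step 12 | 8-[(3R)-7-hydroxy-6-(3-methylbut-2-en-1-yl)chroman-3-yl]-2,2-dimethylchroman-4,5-diol (both epimers at C4) | CC(C)=CCc1cc2c(cc1O)OC[C@@H](c1ccc(O)c3c1OC(C)(C)CC3O)C2
F7 | step 8 | tert-butyl 2-{2-[(3R,4R)-6-bromo-4-[(methylsulfanyl)carbonothioyloxy]-7-(triisopropylsilyloxy)chroman-3-yl]-5-(triisopropylsilyloxy)phenoxy}-2-methylpropanoate | Brc1cc2c(cc1O[Si](C(C)C)(C(C)C)C(C)C)OC[C@@H](c1ccc(O[Si](C(C)C)(C(C)C)C(C)C)cc1OC(C)(C)C(=O)OC(C)(C)C)[C@H]2OC(=S)SC
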